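The readings come from a simulation from invented constants; the scatter is artificial.

The ash run gives us the one constant we need. By its last reading, at 90.0 s, it holds 7.4% of E, while the fraction of charge in D, integrated over time by trapezia through its readings, comes to 46.6 s.

| flask | Q | remark | time |
|---|---|---|---|
| birch | 29 mM | run made earlier |  |
| ash | 64 mM | run made earlier |  |
| west | 43 mM |  | 2.0 min |
| south-east | 43 mM |  | 5.0 min |
| south | 43 mM |  | 12 min |

| run | time / s | D / % | E / % | Q / % | L / % |
|---|---|---|---|---|---|
| birch | 10.0 | 27.9 | 0.9 | 35.1 | 32.4 |
| birch | 20.0 | 43.5 | 0 | 25.3 | 23.3 |
| birch | 40.0 | 65.1 | 3.3 | 16.7 | 12.1 |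
| birch | 90.0 | 85.0 | 8.0 | 5.8 | 0 |
| ash | 25.0 | 41.0 | 1.1 | 21.8 | 27.8 |
| ash | 50.0 | 63.8 | 1.3 | 12.5 | 13.7 |
| ash | 80.0 | 75.3 | 5.7 | 7.7 | 1.7 |
| ash | 90.0 | 75.0 | 7.4 | 6.1 | 2.6 |

(readings scatter by 1 percentage point)

- in percentages every species weighs as the Q in it: one L counts as two
- a reading or a percentage of D counts all its forms, free or not
- a reading of Q is of its free form alone

1. which of these there is most of at the end, counted by the Q in it, west (L / Q / E / D)
2. which of these there is most of at the end, counted by the Q in it, south-east (L / Q / E / D)
3. which of these there is most of at the end, counted by the Q in it, south (L / Q / E / D)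
4. amount of the one of these that there is most of at the end, in percent of the Q charged, west
5. amount of the one of these that there is most of at the end, in percent of the Q charged, south-east
6. amount of the one of these that there is most of at the end, in percent of the Q charged, south

We take E as the end state and read a first-order drain of D, 0.00159 s⁻¹, which is a reading, since the E behind it scatters by 1 percentage point. If this drain acted on the whole charge from one moment on, the same E would put that moment at a lag of 41.6 s. The fraction in E is then one minus the exponential of the drain constant times the time after the lag. From this we define the crossing time, the moment at which E equals the rest of the charge: 7.97 min. It falls later than south-east's 5.0 min and earlier than south's 12 min. So we expect D to lead in west and south-east, and E in south. Our curve gives E of 11.7% in west, 33.7% in south-east and 66.0% in south.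

For west, south-east and south in turn, the forecast names D, D and E, with 81% (76% to 86%), 63% (55% to 71%) and 64% (52% to 75%). For south it says “so E has overtaken D”, with a figure for E lower than that of our curve.

The flasks give D at 83.1% in west, D at 65.4% in south-east and E at 68.0% in south, with D counted in all its forms.

    Q → D (k = 0.0550 s⁻¹)
    2 Q ⇌ L (K = 36.0 M⁻¹, k = 3.50 M⁻¹ s⁻¹)
    D → E (k = 0.00170 s⁻¹)
    Q + D ⇌ X, settled at all times (K = 26.0 M⁻¹)

South and west have the same charge, and south's E of 68.0% drops to 11.7% at west's time, so the difference in time is the main reason. The half-life of free D by the reaction to E alone, 6.8 min, is far longer than that of Q by the reaction to D alone, 0.21 min; D to E is the rate-limiting step on the way to E. South is read 4.03 min past the crossing time. The neighbour reading of south-east at 3.0 min comes before it, so the curve through 7.97 min gives E of 19.7%, and that flask holds 19.9%.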